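The data come from a simulation for substances that don't exist; noise was put on by code.

A chain length cannot be read from Thursday's and Friday's runs, for they give Z and leave the number of chains unseen, but the ratio of two lengths may still be reached.

| flask | X | G | remark | time |
|---|---|---|---|---|
| Thursday's | 1 M | 7 mol% | run made earlier |  |
| Friday's | 1 M | 11 mol% | run made earlier |  |
| green | 1.0 M | 5 mol% |  | 10 min |
| teal | 1.0 M | 5 mol% |  | 6.0 min |

| run | time / min | Z / % |
|---|---|---|
| Thursday's | 2.00 | 1.1 |
| Thursday's | 4.00 | 2.6 |
| Thursday's | 6.00 | 4.1 |
| Thursday's | 8.00 | 5.6 |
| Thursday's | 10.0 | 6.7 |
| Friday's | 2.00 | 1.9 |
| Friday's | 4.00 | 4.2 |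
| Friday's | 6.00 | 5.8 |
| Friday's | 8.00 | 7.3 |
| Friday's | 10.0 | 9.2 |

(standard deviation of a reading: 0.3 percentage points)

- the average divides the monomer in chains by the number of chains begun, living and dead together
- what was read earlier has a scatter of 0.3 percentage points, one standard deviation
- the earlier runs do not show the number of chains; that part of a forecast is a guess

- which of the two ends with the longer chains by the average number of monomer units in a chain (chains begun, living or dead) ("neither" if they lie within 10 %) (green / teal / neither)
- average number of monomer units in a chain (chains begun, living or dead) at the end, green
- average number of monomer units in a chain (chains begun, living or dead) at the end, teal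

Both runs climb on nearly straight lines, which suggests that the number of growing ends stands still from the first reading to the last, and my own bet, which the readings cannot prove, is that the count of chains begun is frozen too once the flask is under way. Length is then Z over a constant, so green and teal, one recipe stopped at different times, differ in length as they differ in Z. You can reach that ratio by two ways. By the clock, a straight line through the origin makes it the later stopping time over the earlier, 1.67, the stop ratio. From the readings, Z at those same two times gives 1.63 on Thursday's run and 1.59 on Friday's, and with a scatter of 0.3 percentage points on each reading these stand close to the clock's figure, so the two ways agree on the ratio of Z, though the step from Z to length still rests on my bet in both. The stop ratio exceeds one by 67.0 %, more than the margin of 10 %, so I commit to green as the longer, while the absolute lengths remain a guess.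

The forecast differs from this: it says neither, with 200 (range 20 to 2000) for green and 200 (range 20 to 2000) for teal, holding that “monomer per chain doesn't depend on stopping time”.

The flask gives green, with 77.4 for green and 46.7 for teal.

    X + G → Q + Z (k = 0.00110 /M/s)
    X + Q → Z + Q, rate k2*[Q]*[X] (k = 0.140 /M/s)
    X + G → L (k = 0.0870 /M/s)
    G → J (k = 4.60 × 10⁻⁴ /s)

The lengths stand at 1.66 to one, beside the stop ratio of 1.67, and in teal Q reads 6.21 × 10⁻⁴ M at 3.00 min and 6.21 × 10⁻⁴ M at 6.00 min. The neighbouring flask is teal stopped at 1.5 min, where G, the limiting reagent, is down to 0.050 % of its charge and Q already reads 6.21 × 10⁻⁴ M. Its stop ratio against teal is 4.00, so dividing teal's length by it gives 11.7, and that flask gives 11.4.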